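All runs are calculated with constants of no real substance, noise included.

**The stall.** Friday's run stops near 10.0% substrate at equal charges, while Thursday's, with excess partner, reaches 0%. I want to know what that stall means for a flask that doses substrate.

| flask | substrate | partner | initiator | remark | time |
|---|---|---|---|---|---|
| Friday's | 0.050 M | 0.050 M | 1.2 mM | run made earlier |  |
| Wednesday's | 0.050 M | 0.034 M | 1.2 mM | run made earlier |  |
| Thursday's | 0.050 M | 0.075 M | 1.2 mM | run made earlier |  |
| oak | 0.050 M | 0.0500 M | 1.2 mM | a closed flask charged with all of it at once and left for 1.5 h | 1.5 h |
| maple | 0.050 M | 0.0500 M (fed, over 1.20 h) | 1.2 mM | a stirred flask in which partner is dosed at a steady rate over 1.20 h without added volume, worked up at 1.5 h | 1.5 h |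
| larch | 0.050 M | 0.0500 M | 1.2 mM | one stirred flow tank at steady state, fed with the mixture as stated, mean residence time 1.5 h |  |
| elm | 0.050 M (fed, over 1.20 h) | 0.0500 M | 1.2 mM | all but substrate at the start; substrate goes in evenly over 1.20 h, the run ends at 1.5 h | 1.5 h |

| run | time / min | target / % | substrate / % |
|---|---|---|---|
| Friday's | 10.0 | 84.2 | 19.4 |
| Friday's | 20.0 | 89.3 | 9.9 |
| Friday's | 30.0 | 88.4 | 10.0 |
| Friday's | 40.0 | 87.8 | 9.7 |
| Friday's | 50.0 | 88.9 | 10.0 |
| Wednesday's | 15.0 | 64.0 | 34.6 |
| Wednesday's | 30.0 | 63.8 | 35.9 |
| Wednesday's | 40.0 | 62.6 | 36.2 |
| Wednesday's | 60.0 | 63.9 | 35.4 |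
| Wednesday's | 80.0 | 65.2 | 35.5 |
| Thursday's | 15.0 | 93.2 | 8.8 |
| Thursday's | 30.0 | 97.8 | 1.0 |
| Thursday's | 40.0 | 100.7 | 1.4 |
| Thursday's | 60.0 | 99.2 | 0 |
| Thursday's | 80.0 | 101.2 | 0 |

(each reading ± 1 percentage point)

- the stated concentrations are those of everything mixed, before any reaction; amounts are the same in each set-up
- on the list of suspects stand: partner -> decomposed reagent; initiator -> 2 initiating radical; substrate + second chain carrier -> by-product + first chain carrier; partner + first chain carrier -> target + second chain carrier; substrate + initiating radical -> capped initiator + first chain carrier; 2 second chain carrier -> ended chains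
- the feed brings no volume worth counting
- the earlier runs were made in a closed, stirred flask

1. the set-up with the highest amount of target at the outlet or at the end, in percent of the substrate put in ("none" if the first two lie within 2 percentage points) (oak / maple / larch / elm / none)
2. amount of target at the outlet or at the end, in percent of the substrate put in, oak
3. amount of target at the outlet or at the end, in percent of the substrate put in, maple
4. amount of target at the outlet or at the end, in percent of the substrate put in, larch
5. amount of target at the outlet or at the end, in percent of the substrate put in, elm

**Two constants.** Thursday's 8.8% at 15.0 min gives a pseudo-first-order substrate clock of 0.162 min⁻¹. Friday's target stops with substrate left at equal charges, so I take partner as its limiting reagent and let it also decay to decomposed reagent with constant kd. Dividing partner's balance by substrate's, and putting partner at zero where Friday's substrate stops at fraction a, gives m equal to a raised to one minus m, with m the ratio of kd to the clock. Repeated substitution gives m = 0.136, so kd is 0.0220 min⁻¹.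

**First instants.** In elm the partner charge stands waiting while substrate builds up, and I count partner's loss as decay for one clock time, 6.17 min. In my reckoning that leaves elm's [partner] at 0.0436 M.

**The middle.** Because the clock time is shorter than the dosing time, I take elm's [substrate] as nearly constant and freeze it (quasi-steady state): the clock consumes substrate as it arrives, at 0.0417 M h⁻¹. Decay at first takes 0.0576 M h⁻¹, more than that feed.

**The end.** With both drains, my reckoning puts elm's partner at zero after 39.4 min of this stage, before dosing stops. In this reckoning substrate fed afterwards makes no target, and the pool standing at that moment equals the feed of the first 6.17 min. So target is the race share, the time partner lasts against the feed, divided by the dosing time: 54.8%.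

**The forecast.** It gives 89% for oak, 97% for maple, 93% for larch and 55% for elm, and names maple. Of elm it says “partner sits decaying while substrate trickles in”.

**The result.** Oak gives 89.9%, maple 99.9%, larch 93.4% and elm 54.2%, so maple leads.

    partner → decomposed reagent (k = 0.0230 min⁻¹)
    initiator → 2 initiating radical (k = 0.00200 min⁻¹)
    substrate + second chain carrier → by-product + first chain carrier (k = 24000 M⁻¹ s⁻¹)
    partner + first chain carrier → target + second chain carrier (k = 5.30 × 10⁵ M⁻¹ min⁻¹)
    substrate + initiating radical → capped initiator + first chain carrier (k = 4.80 × 10⁵ M⁻¹ s⁻¹)
    2 second chain carrier → ended chains (k = 2.90 × 10⁶ M⁻¹ s⁻¹)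

**Coming to rest.** The race share 54.8% stands beside elm's 54.2%. For the neighbour, elm with 0.085 M of substrate, it gives 37.6%, and that flask ends at 37.4%. Elm at 15.0 h still holds 54.2% target, with partner at 0%. Between 1.50 h and then, elm's substrate goes from 45.5% to 42.2%, and initiator from 83.5% to 16.5% of its charge, while capped initiator reaches 0.00200 M.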